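The runs are simulated for an exercise, noise included.

The vessel is closed and stirred under held gas, which feeds reagent into solution, and reagent turns starting material into target over the catalyst and into uncatalysed product without it.

common to all: starting material 10 mM; gas 2.7 mM (held)

| charge | second substrate | free catalyst | remark |
|---|---|---|---|
| elm | 10 mM | 16 µM | the very flask that is asked about, followed so far |
| oak | 10 mM | 8 µM | run made earlier |
| flask | 10.0 mM | 16 µM |  |

- elm (time / min: target / %, starting material / %): 2.50: 0.4, 99.9; 8.00: 0.5, 99.8; 12.0: 0.2, 98.7; 20.0: 1.8, 97.1; 30.0: 2.7, 96.0; 40.0: 4.0, 93.1
- oak (time / h: target / %, starting material / %): 0.200: 0.1, 99.6; 0.667: 2.4, 95.6; 1.00: 3.5, 91.0; 1.50: 7.0, 85.2; 2.50: 11.7, 74.4; 3.00: 14.2, 68.8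

(readings scatter by 0.3 percentage points)

1. factor on the rate of making target when 30 % of the starting material are converted if second substrate is charged twice over
2. factor on the rate when 30 % of the starting material are converted if free catalyst is charged at 1.5 µM instead

- at the start none of reagent is dissolved
- what was read earlier has a scatter of 0.3 percentage points, one standard deviation
- steps thought possible: starting material + free catalyst <-> catalyst intermediate A; reagent + catalyst intermediate A -> free catalyst + target; second substrate + free catalyst <-> catalyst intermediate B; reagent + catalyst intermediate B -> free catalyst + second product; starting material + reagent -> uncatalysed product; gas <-> reagent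
- no earlier run changes the charge of second substrate; that part of a forecast is a guess

Let x be the fraction of starting material left, and Y and U the target and uncatalysed product as fractions of its charge. Both routes are first order in reagent, so reagent cancels from their quotient. If the catalyst rests mainly as catalyst intermediate A (the resting state, assumed here), the quotient integrates in closed form:

dY/dU = s/x

Y = s ln[(1 + s)/(x + s)]

The oak run at 3.00 h reads Y = 14.2 % and, by difference, U = 17.0 %, which with x taken at its mean gives the reading s = 0.705 at 8 µM. Scaled with the catalyst charge, the split number, catalysed over uncatalysed rate at full starting material, is 1.41 for the elm flask.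

The bench rule that target rate follows the catalyst charge gives 0.0938, with reagent level held fixed. At 30 % conversion, however, s/x is 2.01 in the elm flask, so the catalysed draw on reagent exceeds the uncatalysed one, and at 1.5 µM it is 0.189. With the draw of these two routes held fixed instead, my reckoning gives 0.238, so I commit to a factor between these two values for 1.5 µM of free catalyst and reckon none for doubled second substrate, since no run varies that charge.

The forecast gives a factor of 0.85 (0.5 to 1.02) for doubled second substrate and 0.21 (0.15 to 0.32) for 1.5 µM of free catalyst, on the ground “so reagent supply looks nearly limiting”.

The flask gives a factor of 0.854 for doubled second substrate and 0.111 for 1.5 µM of free catalyst, the forecast's value for the latter being too high by a factor of 1.89.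

    starting material + free catalyst ⇌ catalyst intermediate A (K = 7550 M⁻¹, k = 57600 M⁻¹ h⁻¹)
    reagent + catalyst intermediate A → free catalyst + target (k = 44000 M⁻¹ h⁻¹)
    second substrate + free catalyst ⇌ catalyst intermediate B (K = 130 M⁻¹, k = 81300 M⁻¹ h⁻¹)
    reagent + catalyst intermediate B → free catalyst + second product (k = 1.36 × 10⁵ M⁻¹ h⁻¹)
    starting material + reagent → uncatalysed product (k = 35.4 M⁻¹ h⁻¹)
    gas ⇌ reagent, rate k6*(csat - [reagent]) (kL = 2.33 h⁻¹)

At 3.00 h catalyst intermediate A holds 68.0 % of the catalyst charged, beside catalyst intermediate B at 14.2 % and free catalyst at 17.8 %. With s = 1.41 and x = 60 %, Y comes to 25.6 %, and the flask holds 26.0 % target at 3.00 h.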